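**Retrosynthetic overview**
1. Target ⇐ protected bis-dihydrobenzofuran ⇐ tetrahydrofuran-core dialdehyde + 2 aryl Grignard + 2 chiral benzylsulfonium ylide. Both dihydrobenzofuran rings close in one flask by a twofold o-quinone methide/[4+1] annulation, which sets four stereocentres.
2. Dialdehyde ⇐ tetraaryl-tetrahydrofuran, by ring bromination para to a silyloxy group, Br/Li exchange–formylation and silyl-to-carbonate exchange.
3. Tetrahydrofuran (2,3-cis/3,4-trans/4,5-trans) ⇐ C2-symmetric (1S,2S,3S,4S)-1,4-diol, closed with inversion at one of its two equivalent carbinols.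
4. Diol ⇐ stereolabile 1,4-diketone (twofold dynamic kinetic hydrogenation) ⇐ oxidative homodimerisation of two molecules of a deoxybenzoin ⇐ ketone α-arylation.
5. Ring order: tetrahydrofuran first, then the two dihydrobenzofurans together.

Assumption: the ylide from (1R,4R,5R)-isothiocineole is taken to transfer its benzylidene carbon with the facial sense that gives 2S in the dihydrobenzofuran; if the sense is the opposite, the (1S,4S,5S)-sulfide is used with no other change.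

**Route**

Step 1
Reactants: 1 5-bromoresorcinol; 2 triisopropylsilyl chloride
Product: 3 1-bromo-3,5-bis(triisopropylsilyloxy)benzene
Conditions: TIPSCl (2.2 equiv), imidazole, DMF, rt
Reagents that add atoms: triisopropylsilyl chloride, CC(C)[Si](Cl)(C(C)C)C(C)C
Why: Standard phenol O-silylation; TIPS is chosen because it survives the base, organolithium and hydrogenation steps that follow.

Step 2
Reactants: 4 4'-hydroxyacetophenone; 2 triisopropylsilyl chloride
Product: 5 1-[4-(triisopropylsilyloxy)phenyl]ethan-1-one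
Conditions: TIPSCl, imidazole, DMF, rt
Reagents that add atoms: triisopropylsilyl chloride, CC(C)[Si](Cl)(C(C)C)C(C)C
Why: Standard phenol O-silylation.

Step 3
Reactants: 3 1-bromo-3,5-bis(triisopropylsilyloxy)benzene; 5 1-[4-(triisopropylsilyloxy)phenyl]ethan-1-one
Product: 6 2-[3,5-bis(triisopropylsilyloxy)phenyl]-1-[4-(triisopropylsilyloxy)phenyl]ethan-1-one
Conditions: Pd(OAc)2 (2 mol%), XPhos (4 mol%), K3PO4, toluene, 90 °C (5 in slight excess)
Reagents that add atoms: none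
Why: Pd-catalysed ketone α-arylation (Buchwald–Hartwig type); a methyl ketone with a bulky biarylphosphine stops cleanly at mono-arylation.

Step 4
Reactants: 6 2-[3,5-bis(triisopropylsilyloxy)phenyl]-1-[4-(triisopropylsilyloxy)phenyl]ethan-1-one (two molecules; one reacts as its enolate, the other as its alpha-iodo derivative)
Product: 9 2,3-bis[3,5-bis(triisopropylsilyloxy)phenyl]-1,4-bis[4-(triisopropylsilyloxy)phenyl]butane-1,4-dione (racemic/meso mixture), via lithium enolate 7 (not isolated), via alpha-iodo ketone 8 (not isolated)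
Conditions: LiN(i-Pr)2 (1.05 equiv per ketone), THF, −78 °C; I2 (0.5 equiv per ketone), −78 °C → rt
Reagents that add atoms: second molecule of ketone 6 (the coupling partner; it reacts as the alpha-iodo ketone 8 made from it in the flask), O=C(Cc1cc(O[Si](C(C)C)(C(C)C)C(C)C)cc(O[Si](C(C)C)(C(C)C)C(C)C)c1)c1ccc(O[Si](C(C)C)(C(C)C)C(C)C)cc1
Why: Oxidative enolate homocoupling (the classical deoxybenzoin dimerisation) joins two molecules of 6 at their α-carbons: half of the enolate is iodinated and the other half displaces iodide; no stereocontrol is needed because C2/C3 stay epimerisable and are set in step 5.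

Step 5
Reactants: 9 2,3-bis[3,5-bis(triisopropylsilyloxy)phenyl]-1,4-bis[4-(triisopropylsilyloxy)phenyl]butane-1,4-dione
Product: 11 (1S,2S,3S,4S)-2,3-bis[3,5-bis(triisopropylsilyloxy)phenyl]-1,4-bis[4-(triisopropylsilyloxy)phenyl]butane-1,4-diol, via hydroxy ketone 10 (not isolated)
Conditions: trans-RuCl2[(R)-xylbinap][(R)-daipen] (2 mol%), t-BuOK (20 mol%), i-PrOH/toluene, H2 (10 atm), 30 °C
Reagents that add atoms: none
Why: Proposed new method: twofold Noyori-type asymmetric hydrogenation under dynamic kinetic resolution, in which t-BuOK keeps both α-aryl centres epimerising through their enolates while the catalyst makes each carbinol S and reduces fastest the epimer whose α-aryl group lies anti to the incoming hydride (Felkin–Anh), i.e. the (S)-α-epimer, so both halves converge on the like (S,S) pair and racemic and meso 9 funnel into one C2-symmetric diol; closest known reaction type is the dynamic kinetic hydrogenation of single α-aryl ketones.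

Step 6
Reactants: 11 (1S,2S,3S,4S)-2,3-bis[3,5-bis(triisopropylsilyloxy)phenyl]-1,4-bis[4-(triisopropylsilyloxy)phenyl]butane-1,4-diol
Product: 13 (2R,3S,4S,5S)-3,4-bis[3,5-bis(triisopropylsilyloxy)phenyl]-2,5-bis[4-(triisopropylsilyloxy)phenyl]tetrahydrofuran, via monomesylate 12 (not isolated)
Conditions: MsCl (1.05 equiv), Et3N, CH2Cl2, −40 → 0 °C
Reagents that add atoms: none
Why: Cyclodehydration of a 1,4-diol through its monomesylate (intramolecular Williamson-type etherification): the two carbinols are equivalent, the activated one is closed with inversion (or, via the benzylic cation, anti to the neighbouring aryl, which gives the same result) and becomes R (4,5-trans in target numbering), while the untouched one stays S and provides the cis aryl pair.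

Step 7
Reactants: 13 (2R,3S,4S,5S)-3,4-bis[3,5-bis(triisopropylsilyloxy)phenyl]-2,5-bis[4-(triisopropylsilyloxy)phenyl]tetrahydrofuran; 14 N-bromosuccinimide
Product: 15 (2R,3S,4S,5S)-3,4-bis[2-bromo-3,5-bis(triisopropylsilyloxy)phenyl]-2,5-bis[4-(triisopropylsilyloxy)phenyl]tetrahydrofuran
Conditions: NBS (2.05 equiv), MeCN/CH2Cl2, 0 °C, dark
Reagents that add atoms: N-bromosuccinimide, O=C1CCC(=O)N1Br
Why: Electrophilic aromatic bromination of the two doubly activated resorcinol rings para to one silyloxy group; the position between the two TIPS ethers is blocked and the two ortho sites of each ring are equivalent, so one dibromide forms and the ring stereocentres are untouched.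

Step 8
Reactants: 15 (2R,3S,4S,5S)-3,4-bis[2-bromo-3,5-bis(triisopropylsilyloxy)phenyl]-2,5-bis[4-(triisopropylsilyloxy)phenyl]tetrahydrofuran; 16 N,N-dimethylformamide
Product: 18 2,2'-[(2R,3S,4S,5S)-2,5-bis[4-(triisopropylsilyloxy)phenyl]tetrahydrofuran-3,4-diyl]bis[4,6-bis(triisopropylsilyloxy)benzaldehyde], via dilithio arene 17 (not isolated)
Conditions: t-BuLi (4.1 equiv), Et2O/THF, −78 °C; DMF; H2O
Reagents that add atoms: N,N-dimethylformamide, CN(C)C=O
Why: Bromine–lithium exchange followed by Bouveault formylation; the exchange is much faster than benzylic deprotonation at −78 °C and TIPS does not migrate to carbon at this temperature.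

Step 9
Reactants: 18 dialdehyde from step 8; 19 di-tert-butyl dicarbonate
Product: 21 hexakis(tert-butyl carbonate) of 2,2'-[(2R,3S,4S,5S)-2,5-bis(4-hydroxyphenyl)tetrahydrofuran-3,4-diyl]bis(4,6-dihydroxybenzaldehyde), via hexaphenol dialdehyde 20 (not isolated)
Conditions: TBAF, AcOH, THF, 0 °C → rt; then Boc2O, DMAP (cat.), i-Pr2NEt, CH2Cl2, rt
Reagents that add atoms: di-tert-butyl dicarbonate, CC(C)(C)OC(=O)OC(=O)OC(C)(C)C
Why: Buffered fluoride desilylation then phenol O-acylation; the ortho carbonate is the trigger for step 11, and the other four carbonates make the remaining rings electron-poor, which protects the acid- and base-sensitive cis centre of the tetrahydrofuran.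

Step 10
Reactants: 22 4-(tert-butyldimethylsilyloxy)benzyl bromide; 23 (1R,4R,5R)-isothiocineole; 24 silver trifluoromethanesulfonate (AgOTf)
Product: 25 (1R,4R,5R)-6-[4-(tert-butyldimethylsilyloxy)benzyl]-4,7,7-trimethyl-6-thiabicyclo[3.2.1]octan-6-ium triflate
Conditions: AgOTf, CH2Cl2, rt, dark
Reagents that add atoms: silver trifluoromethanesulfonate, [Ag+].[O-]S(=O)(=O)C(F)(F)F
Why: S-alkylation of the sulfide on its less hindered lone pair gives one sulfonium diastereomer; silver removes bromide so the salt cannot revert.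

Step 11
Reactants: 21 hexacarbonate dialdehyde from step 9; 3 1-bromo-3,5-bis(triisopropylsilyloxy)benzene (as its Grignard reagent, two aryl groups are taken up); 25 sulfonium triflate from step 10 (as its ylide, two benzylidene groups are taken up)
Product: 28 fully protected target (two TBS ethers; four TIPS ethers; four tert-butyl carbonates), via bis(bromomagnesium alkoxide) 26 (not isolated), via bis(o-quinone methide) 27 (not isolated)
Conditions: ArMgBr from 3 + Mg (THF; 2.1 equiv) added to 21, THF, −78 °C; then ylide from 25 + LiN(SiMe3)2 (3 equiv, THF, −78 °C); −78 → −10 °C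
Reagents that add atoms: 3,5-bis(triisopropylsilyloxy)phenylmagnesium bromide (made in the flask from 3 and Mg; one per aldehyde), Br[Mg]c1cc(O[Si](C(C)C)(C(C)C)C(C)C)cc(O[Si](C(C)C)(C(C)C)C(C)C)c1; benzylidene sulfonium ylide (made in the flask from 25 and LiN(SiMe3)2; one per o-quinone methide), C[C@@H]1CC[C@@H]2C[C@H]1[S+]([CH-]c1ccc(O[Si](C)(C)C(C)(C)C)cc1)C2(C)C
Why: Proposed new method: each aldehyde takes up the aryl Grignard, the ortho carbonate migrates to the new alkoxide and is expelled to give an o-quinone methide (known anionic carbonate-migration cascade), the benzylic sulfonium ylide adds to its exocyclic carbon and the phenoxide then displaces the sulfide with inversion (known o-quinone methide/sulfur ylide [4+1] annulation, precedented with acyl-stabilised ylides), with the chiral sulfide fixing the attacking face of the ylide carbon and hence C2 (S) and the anti-betaine/5-exo-tet closure giving the 2,3-trans ring and hence C3 (S), twice in one flask.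

Step 12
Reactants: 28 fully protected target from step 11
Product: 30 CNP0270490.1 (target), via desilylated tetracarbonate 29 (not isolated)
Conditions: TBAF, AcOH, THF, 0 °C → rt; then piperidine, MeOH, rt
Reagents that add atoms: none
Why: Buffered fluoride cleavage of the aryl silyl ethers, then aminolysis of the aryl tert-butyl carbonates; no acid, so the 2,3-cis centre of the tetrahydrofuran and the benzylic ethers are not ionised.

**Compound list**
1 | 5-bromoresorcinol | Oc1cc(O)cc(Br)c1 | starting material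
2 | triisopropylsilyl chloride | CC(C)[Si](Cl)(C(C)C)C(C)C | starting material
3 | 1-bromo-3,5-bis(triisopropylsilyloxy)benzene | Brc1cc(O[Si](C(C)C)(C(C)C)C(C)C)cc(O[Si](C(C)C)(C(C)C)C(C)C)c1 | intermediate
4 | 4'-hydroxyacetophenone | CC(=O)c1ccc(O)cc1 | starting material
5 | 1-[4-(triisopropylsilyloxy)phenyl]ethan-1-one | CC(=O)c1ccc(O[Si](C(C)C)(C(C)C)C(C)C)cc1 | intermediate
6 | 2-[3,5-bis(triisopropylsilyloxy)phenyl]-1-[4-(triisopropylsilyloxy)phenyl]ethan-1-one | O=C(Cc1cc(O[Si](C(C)C)(C(C)C)C(C)C)cc(O[Si](C(C)C)(C(C)C)C(C)C)c1)c1ccc(O[Si](C(C)C)(C(C)C)C(C)C)cc1 | intermediate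
7 | lithium (Z)-enolate of 6 | [Li+].[O-]/C(=C\c1cc(O[Si](C(C)C)(C(C)C)C(C)C)cc(O[Si](C(C)C)(C(C)C)C(C)C)c1)c1ccc(O[Si](C(C)C)(C(C)C)C(C)C)cc1 | intermediate
8 | 2-iodo derivative of 6 (racemic) | O=C(C(I)c1cc(O[Si](C(C)C)(C(C)C)C(C)C)cc(O[Si](C(C)C)(C(C)C)C(C)C)c1)c1ccc(O[Si](C(C)C)(C(C)C)C(C)C)cc1 | intermediate
9 | 2,3-bis[3,5-bis(triisopropylsilyloxy)phenyl]-1,4-bis[4-(triisopropylsilyloxy)phenyl]butane-1,4-dione, racemic/meso mixture, C2 and C3 epimerisable | O=C(c1ccc(O[Si](C(C)C)(C(C)C)C(C)C)cc1)C(c1cc(O[Si](C(C)C)(C(C)C)C(C)C)cc(O[Si](C(C)C)(C(C)C)C(C)C)c1)C(c1cc(O[Si](C(C)C)(C(C)C)C(C)C)cc(O[Si](C(C)C)(C(C)C)C(C)C)c1)C(=O)c1ccc(O[Si](C(C)C)(C(C)C)C(C)C)cc1 | intermediate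
10 | (3S,4S)-4-hydroxy-2,3-bis[3,5-bis(triisopropylsilyloxy)phenyl]-1,4-bis[4-(triisopropylsilyloxy)phenyl]butan-1-one, C2 still epimerising | O[C@H](c1ccc(O[Si](C(C)C)(C(C)C)C(C)C)cc1)[C@H](c1cc(O[Si](C(C)C)(C(C)C)C(C)C)cc(O[Si](C(C)C)(C(C)C)C(C)C)c1)C(c1cc(O[Si](C(C)C)(C(C)C)C(C)C)cc(O[Si](C(C)C)(C(C)C)C(C)C)c1)C(=O)c1ccc(O[Si](C(C)C)(C(C)C)C(C)C)cc1 | intermediate
11 | (1S,2S,3S,4S)-2,3-bis[3,5-bis(triisopropylsilyloxy)phenyl]-1,4-bis[4-(triisopropylsilyloxy)phenyl]butane-1,4-diol (C2-symmetric) | O[C@H](c1ccc(O[Si](C(C)C)(C(C)C)C(C)C)cc1)[C@H](c1cc(O[Si](C(C)C)(C(C)C)C(C)C)cc(O[Si](C(C)C)(C(C)C)C(C)C)c1)[C@@H](c1cc(O[Si](C(C)C)(C(C)C)C(C)C)cc(O[Si](C(C)C)(C(C)C)C(C)C)c1)[C@H](O)c1ccc(O[Si](C(C)C)(C(C)C)C(C)C)cc1 | intermediate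
12 | mono-methanesulfonate of 11 (all four centres as in 11) | O[C@H](c1ccc(O[Si](C(C)C)(C(C)C)C(C)C)cc1)[C@H](c1cc(O[Si](C(C)C)(C(C)C)C(C)C)cc(O[Si](C(C)C)(C(C)C)C(C)C)c1)[C@@H](c1cc(O[Si](C(C)C)(C(C)C)C(C)C)cc(O[Si](C(C)C)(C(C)C)C(C)C)c1)[C@H](OS(C)(=O)=O)c1ccc(O[Si](C(C)C)(C(C)C)C(C)C)cc1 | intermediate
13 | (2R,3S,4S,5S)-3,4-bis[3,5-bis(triisopropylsilyloxy)phenyl]-2,5-bis[4-(triisopropylsilyloxy)phenyl]tetrahydrofuran (aryls 2,3-trans, 3,4-trans, 4,5-cis) | CC(C)[Si](C(C)C)(C(C)C)Oc1cc(O[Si](C(C)C)(C(C)C)C(C)C)cc(c1)[C@@H]1[C@@H](c2cc(O[Si](C(C)C)(C(C)C)C(C)C)cc(O[Si](C(C)C)(C(C)C)C(C)C)c2)[C@H](c2ccc(O[Si](C(C)C)(C(C)C)C(C)C)cc2)O[C@@H]1c1ccc(O[Si](C(C)C)(C(C)C)C(C)C)cc1 | intermediate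
14 | N-bromosuccinimide | O=C1CCC(=O)N1Br | starting material
15 | (2R,3S,4S,5S)-3,4-bis[2-bromo-3,5-bis(triisopropylsilyloxy)phenyl]-2,5-bis[4-(triisopropylsilyloxy)phenyl]tetrahydrofuran | CC(C)[Si](C(C)C)(C(C)C)Oc1cc(O[Si](C(C)C)(C(C)C)C(C)C)c(Br)c(c1)[C@@H]1[C@@H](c2cc(O[Si](C(C)C)(C(C)C)C(C)C)cc(O[Si](C(C)C)(C(C)C)C(C)C)c2Br)[C@H](c2ccc(O[Si](C(C)C)(C(C)C)C(C)C)cc2)O[C@@H]1c1ccc(O[Si](C(C)C)(C(C)C)C(C)C)cc1 | intermediate
16 | N,N-dimethylformamide | CN(C)C=O | starting material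
17 | dilithio arene from 15 (Li in place of each Br) | CC(C)[Si](C(C)C)(C(C)C)Oc1cc(O[Si](C(C)C)(C(C)C)C(C)C)c([Li])c(c1)[C@@H]1[C@@H](c2cc(O[Si](C(C)C)(C(C)C)C(C)C)cc(O[Si](C(C)C)(C(C)C)C(C)C)c2[Li])[C@H](c2ccc(O[Si](C(C)C)(C(C)C)C(C)C)cc2)O[C@@H]1c1ccc(O[Si](C(C)C)(C(C)C)C(C)C)cc1 | intermediate
18 | 2,2'-[(2R,3S,4S,5S)-2,5-bis[4-(triisopropylsilyloxy)phenyl]tetrahydrofuran-3,4-diyl]bis[4,6-bis(triisopropylsilyloxy)benzaldehyde] | CC(C)[Si](C(C)C)(C(C)C)Oc1cc(O[Si](C(C)C)(C(C)C)C(C)C)c(C=O)c(c1)[C@@H]1[C@@H](c2cc(O[Si](C(C)C)(C(C)C)C(C)C)cc(O[Si](C(C)C)(C(C)C)C(C)C)c2C=O)[C@H](c2ccc(O[Si](C(C)C)(C(C)C)C(C)C)cc2)O[C@@H]1c1ccc(O[Si](C(C)C)(C(C)C)C(C)C)cc1 | intermediate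
19 | di-tert-butyl dicarbonate | CC(C)(C)OC(=O)OC(=O)OC(C)(C)C | starting material
20 | 2,2'-[(2R,3S,4S,5S)-2,5-bis(4-hydroxyphenyl)tetrahydrofuran-3,4-diyl]bis(4,6-dihydroxybenzaldehyde) | Oc1cc(O)c(C=O)c(c1)[C@@H]1[C@@H](c2cc(O)cc(O)c2C=O)[C@H](c2ccc(O)cc2)O[C@@H]1c1ccc(O)cc1 | intermediate
21 | hexakis(tert-butyl carbonate) of 20 | CC(C)(C)OC(=O)Oc1cc(OC(=O)OC(C)(C)C)c(C=O)c(c1)[C@@H]1[C@@H](c2cc(OC(=O)OC(C)(C)C)cc(OC(=O)OC(C)(C)C)c2C=O)[C@H](c2ccc(OC(=O)OC(C)(C)C)cc2)O[C@@H]1c1ccc(OC(=O)OC(C)(C)C)cc1 | intermediate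
22 | 4-(tert-butyldimethylsilyloxy)benzyl bromide | BrCc1ccc(O[Si](C)(C)C(C)(C)C)cc1 | starting material
23 | (1R,4R,5R)-isothiocineole (4,7,7-trimethyl-6-thiabicyclo[3.2.1]octane) | C[C@@H]1CC[C@@H]2C[C@H]1SC2(C)C | starting material
24 | silver trifluoromethanesulfonate (AgOTf) | [Ag+].[O-]S(=O)(=O)C(F)(F)F | starting material
25 | (1R,4R,5R)-6-[4-(tert-butyldimethylsilyloxy)benzyl]-4,7,7-trimethyl-6-thiabicyclo[3.2.1]octan-6-ium triflate (one sulfonium diastereomer; sulfur configuration not drawn) | C[C@@H]1CC[C@@H]2C[C@H]1[S+](Cc1ccc(O[Si](C)(C)C(C)(C)C)cc1)C2(C)C.[O-]S(=O)(=O)C(F)(F)F | intermediate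
26 | bis(bromomagnesium alkoxide) from twofold aryl addition to 21 (carbinol carbons as an epimer mixture) | CC(C)(C)OC(=O)Oc1cc(OC(=O)OC(C)(C)C)c(C(O[Mg]Br)c2cc(O[Si](C(C)C)(C(C)C)C(C)C)cc(O[Si](C(C)C)(C(C)C)C(C)C)c2)c(c1)[C@@H]1[C@@H](c2cc(OC(=O)OC(C)(C)C)cc(OC(=O)OC(C)(C)C)c2C(O[Mg]Br)c2cc(O[Si](C(C)C)(C(C)C)C(C)C)cc(O[Si](C(C)C)(C(C)C)C(C)C)c2)[C@H](c2ccc(OC(=O)OC(C)(C)C)cc2)O[C@@H]1c1ccc(OC(=O)OC(C)(C)C)cc1 | intermediate
27 | bis(o-quinone methide): each resorcinol ring as a 6-arylmethylene-cyclohexa-2,4-dienone (alkene geometry not fixed) | CC(C)(C)OC(=O)OC1=CC(=O)C(=Cc2cc(O[Si](C(C)C)(C(C)C)C(C)C)cc(O[Si](C(C)C)(C(C)C)C(C)C)c2)C(=C1)[C@@H]1[C@@H](C2=CC(OC(=O)OC(C)(C)C)=CC(=O)C2=Cc2cc(O[Si](C(C)C)(C(C)C)C(C)C)cc(O[Si](C(C)C)(C(C)C)C(C)C)c2)[C@H](c2ccc(OC(=O)OC(C)(C)C)cc2)O[C@@H]1c1ccc(OC(=O)OC(C)(C)C)cc1 | intermediate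
28 | fully protected target: both dihydrobenzofurans (2S,3S), tetrahydrofuran (2R,3S,4S,5S); TBS on the two 2-(4-hydroxyphenyl) groups, TIPS on the four resorcinol OH, tert-butyl carbonates on both benzofuran 6-OH and both tetrahydrofuran 4-hydroxyphenyl groups | CC(C)(C)[Si](C)(C)Oc1ccc([C@H]2Oc3cc(OC(=O)OC(C)(C)C)cc([C@@H]4[C@@H](c5cc(OC(=O)OC(C)(C)C)cc6c5[C@H](c5cc(O[Si](C(C)C)(C(C)C)C(C)C)cc(O[Si](C(C)C)(C(C)C)C(C)C)c5)[C@@H](c5ccc(O[Si](C)(C)C(C)(C)C)cc5)O6)[C@H](c5ccc(OC(=O)OC(C)(C)C)cc5)O[C@@H]4c4ccc(OC(=O)OC(C)(C)C)cc4)c3[C@@H]2c2cc(O[Si](C(C)C)(C(C)C)C(C)C)cc(O[Si](C(C)C)(C(C)C)C(C)C)c2)cc1 | intermediate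
29 | desilylated tetracarbonate (28 with all six silyl ethers as free OH) | Oc1ccc([C@H]2Oc3cc(OC(=O)OC(C)(C)C)cc([C@@H]4[C@@H](c5cc(OC(=O)OC(C)(C)C)cc6c5[C@H](c5cc(O)cc(O)c5)[C@@H](c5ccc(O)cc5)O6)[C@H](c5ccc(OC(=O)OC(C)(C)C)cc5)O[C@@H]4c4ccc(OC(=O)OC(C)(C)C)cc4)c3[C@@H]2c2cc(O)cc(O)c2)cc1 | intermediate
30 | CNP0270490.1: (2R,3S,4S,5S)-2,5-bis(4-hydroxyphenyl)tetrahydrofuran carrying at C3 and C4 the C4 position of two (2S,3S)-3-(3,5-dihydroxyphenyl)-6-hydroxy-2-(4-hydroxyphenyl)-2,3-dihydrobenzofurans | Oc1ccc([C@H]2Oc3cc(O)cc([C@@H]4[C@@H](c5cc(O)cc6c5[C@H](c5cc(O)cc(O)c5)[C@@H](c5ccc(O)cc5)O6)[C@H](c5ccc(O)cc5)O[C@@H]4c4ccc(O)cc4)c3[C@@H]2c2cc(O)cc(O)c2)cc1 | target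

**Step count and risks**
Total steps: 12. Longest linear sequence: 10 (steps 1, 3 to 9, 11, 12).

Most likely to fail:

Step 11 (key double annulation). Two sources of stereocontrol meet here: the chiral ylide and the already chiral, unsymmetrical core. A mismatched pairing would give 2,3-cis rings or the wrong absolute sense, and excess ylide can attack the aryl carbonates. Fallback, setting out from 21 and returning at 28: after the same aryl Grignard addition, the o-quinone methides are intercepted by 1,4-addition of 4-(tert-butyldimethylsilyloxy)benzylmagnesium bromide (made from 22 and Mg). This gives the bis(1,2-diarylethyl)phenol F4, in which C3 of each future ring is set by the core alone and the wanted epimer is separated. DDQ (CH2Cl2, 0 °C) then removes hydride from the electron-rich silyloxybenzyl CH2 only; the carbonate-bearing aryl groups on the tetrahydrofuran are too electron-poor to react. The free ortho phenol traps the resulting cation anti to the C3 aryl and closes both 2,3-trans rings to 28.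

Step 5 (twofold dynamic kinetic hydrogenation). The ketones are hindered, and if reduction outruns epimerisation the diastereomers are not funnelled. Fallback, setting out from 9 and returning at 11: a static, reagent-controlled reduction with 2-methyl-CBS-oxazaborolidine (used as whichever enantiomer delivers 11) and BH3·SMe2 makes every carbinol S without touching the α-centres. This gives 11 together with the (1S,2R,3R,4S)-diol F2 and the (1S,2R,3S,4S)-diol F3. Diol 11 is separated by chromatography; F2 and F3 are reoxidised with Dess–Martin periodinane to 9, re-equilibrated with DBU and recycled.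

Step 4 (joining two hindered benzylic enolate carbons). Over-oxidation to the enedione and low conversion are the main dangers. Fallback, setting out from 5 (with 3) and returning at 9: the enolate of 5 is dimerised first (LiN(i-Pr)2, then CuCl2, THF/DMF, −78 °C → rt) to 1,4-bis[4-(triisopropylsilyloxy)phenyl]butane-1,4-dione F1, where the new bond joins two unhindered CH2 groups. A twofold Pd-catalysed α-arylation of F1 with 3 (Pd(OAc)2, XPhos, K3PO4, toluene, 100 °C) then gives 9.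

**Further compounds**
F1 | step 4 | 1,4-bis[4-(triisopropylsilyloxy)phenyl]butane-1,4-dione | O=C(CCC(=O)c1ccc(O[Si](C(C)C)(C(C)C)C(C)C)cc1)c1ccc(O[Si](C(C)C)(C(C)C)C(C)C)cc1
F2 | step 5 | (1S,2R,3R,4S)-2,3-bis[3,5-bis(triisopropylsilyloxy)phenyl]-1,4-bis[4-(triisopropylsilyloxy)phenyl]butane-1,4-diol | O[C@H](c1ccc(O[Si](C(C)C)(C(C)C)C(C)C)cc1)[C@@H](c1cc(O[Si](C(C)C)(C(C)C)C(C)C)cc(O[Si](C(C)C)(C(C)C)C(C)C)c1)[C@H](c1cc(O[Si](C(C)C)(C(C)C)C(C)C)cc(O[Si](C(C)C)(C(C)C)C(C)C)c1)[C@H](O)c1ccc(O[Si](C(C)C)(C(C)C)C(C)C)cc1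
F3 | step 5 | (1S,2R,3S,4S)-2,3-bis[3,5-bis(triisopropylsilyloxy)phenyl]-1,4-bis[4-(triisopropylsilyloxy)phenyl]butane-1,4-diol | O[C@H](c1ccc(O[Si](C(C)C)(C(C)C)C(C)C)cc1)[C@@H](c1cc(O[Si](C(C)C)(C(C)C)C(C)C)cc(O[Si](C(C)C)(C(C)C)C(C)C)c1)[C@@H](c1cc(O[Si](C(C)C)(C(C)C)C(C)C)cc(O[Si](C(C)C)(C(C)C)C(C)C)c1)[C@H](O)c1ccc(O[Si](C(C)C)(C(C)C)C(C)C)cc1
F4 | step 11 | ring-opened precursor of 28: each resorcinol ring carries a free ortho OH and a (1S)-1-[3,5-bis(triisopropylsilyloxy)phenyl]-2-[4-(tert-butyldimethylsilyloxy)phenyl]ethyl group; four tert-butyl carbonates as in 28 | Oc1cc(OC(=O)OC(C)(C)C)cc([C@@H]2[C@@H](c3cc(OC(=O)OC(C)(C)C)cc(O)c3[C@H](c3cc(O[Si](C(C)C)(C(C)C)C(C)C)cc(O[Si](C(C)C)(C(C)C)C(C)C)c3)Cc3ccc(O[Si](C)(C)C(C)(C)C)cc3)[C@H](c3ccc(OC(=O)OC(C)(C)C)cc3)O[C@@H]2c2ccc(OC(=O)OC(C)(C)C)cc2)c1[C@@H](Cc1ccc(O[Si](C)(C)C(C)(C)C)cc1)c1cc(O[Si](C(C)C)(C(C)C)C(C)C)cc(O[Si](C(C)C)(C(C)C)C(C)C)c1
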